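**Retrosynthetic overview**

- C2–C1' is cut last: the (2S) centre comes from a rhodium-catalysed asymmetric 1,4-arylation of a 6,8-diprenyl-5,7-disilyloxychromone (rings A and C) with the ring B chromenylboronic acid; the methoxymethyl and silyl groups are removed afterwards.
- Ring C (the pyranone) is cut at O1–C2 and C4–C4a: ortho-formylation of the ring A phenol, ethynyl addition, oxidation and closure through an enaminone.
- The strategy rests on ring A, a benzene with no free position: oxygen at C5, C7 and C8a alternates with prenyl at C6 and C8 and with the acyl-bearing C4a. It is assembled by Danheiser benzannulation of a 2-prenyl-3-silyloxycyclobutenone with a prenyl siloxyalkyne (bonds C8a–C8 and C6–C7, then closure C8a–C4a).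
- Both benzannulation partners come from one siloxyalkyne (the cyclobutenone by ketene cycloaddition); the dimethylpyran ring of ring B comes from 4-bromoresorcinol and 3-methylbut-2-enal.
- Order of ring formation: ring A (step 3), ring C as the chromone (step 6), the dimethylpyran ring on the second branch (step 7); C2 is set in step 10.

Key step: step 3

Assumption: the ester, diketene, 4-bromoresorcinol, 3-methylbut-2-enal and the ligand (S)-MeO-F12-BIPHEP, which is (S)-2,2'-bis[bis(3,4,5-trifluorophenyl)phosphino]-6,6'-dimethoxy-1,1'-biphenyl, are taken as purchasable; the ligand hand in step 10 follows the sense in which (S)-BINAP-type ligands give (S)-3-arylcyclohexanones and would be confirmed on a model chromone.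

**Route**

Step 1
Reactants: 1 ethyl 4-methylpent-3-enoate
Product: 3 triisopropyl[(5-methylhex-4-en-1-yn-1-yl)oxy]silane, via lithium ynolate 2 (not isolated)
Conditions: CH2Br2, lithium 2,2,6,6-tetramethylpiperidide, THF, −78 °C; LiN(SiMe3)2; n-BuLi, −78 → 0 °C; then i-Pr3SiCl, −78 → 25 °C
Reagents that add atoms: dibromomethane, BrCBr; chlorotriisopropylsilane, CC(C)[Si](Cl)(C(C)C)C(C)C
Why: Kowalski ester homologation stopped at the ynolate: LiCHBr2 adds to the ester at −78 °C, the derived dibromoketone enolate undergoes bromine–lithium exchange and 1,2-shift to ynolate 2, and the bulky chlorosilane silylates it on oxygen to give the isolable silyl ynol ether.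

Step 2
Reactants: 3 triisopropyl[(5-methylhex-4-en-1-yn-1-yl)oxy]silane; 4 diketene
Product: 6 2-(3-methylbut-2-enyl)-3-(triisopropylsilyloxy)cyclobut-2-en-1-one, via ketene 5 (not isolated)
Conditions: 4 cracked in a hot tube (550 °C, N2 stream), the ketene passed into 3 in CH2Cl2, 0 → 25 °C; excess ketene vented through a scrubber
Reagents that add atoms: none
Why: Pyrolysis splits diketene into two molecules of ketene, one of which is taken up by 3 in a thermal ketene–alkyne (2+2) cycloaddition in which the nucleophilic prenyl-bearing carbon of the siloxyalkyne bonds to the ketene carbonyl carbon, so that the prenyl group ends at C2 and the silyloxy group at C3 of the cyclobutenone.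

Step 3
Reactants: 6 2-(3-methylbut-2-enyl)-3-(triisopropylsilyloxy)cyclobut-2-en-1-one; 3 triisopropyl[(5-methylhex-4-en-1-yn-1-yl)oxy]silane
Product: 11 2,4-bis(3-methylbut-2-enyl)-3,5-bis(triisopropylsilyloxy)phenol, via vinylketene 7 (not isolated), via 4-vinylcyclobutenone 8 (not isolated), via dienylketene 9 (not isolated), via cyclohexadienone 10 (not isolated)
Conditions: 3 (1.3 equiv), toluene, 80 → 110 °C, sealed tube, argon
Reagents that add atoms: none
Why: Danheiser benzannulation, whose closest precedent is the thermal union of 3-alkyl- and 3-arylcyclobutenones with siloxyalkynes to resorcinol monosilyl ethers; the 3-silyloxy group makes 6 a vinylogous ester within that substrate class, which is the reason for the upper end of the temperature range. Heat opens 6 by conrotatory 4π-electrocyclic cleavage of the C(=O)–CH2 bond to vinylketene 7, which adds 3 in a ketene–alkyne (2+2) cycloaddition to give 8, and a second 4π opening gives dienylketene 9. Ring A then closes by thermal disrotatory 6π electrocyclisation of 9 (bond C8a–C4a), and cyclohexadienone 10 tautomerises irreversibly to phenol 11, so that the two new skeletal bonds are C8a–C8 and C6–C7. No stereocentre is formed; the quaternary carbon of 8 is transient and racemic. The selectivity needed is the orientation of the (2+2) step, and the polarity of the siloxyalkyne secures it: its prenyl-bearing carbon bonds to the ketene carbonyl carbon, which places the free hydroxyl between a prenyl-bearing carbon and the only unsubstituted ring carbon. Reversible opening of 8 funnels material through the dienylketene geometry that can cyclise, and the slight excess of 3 keeps 7 from dimerising or acylating 11.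

Step 4
Reactants: 11 2,4-bis(3-methylbut-2-enyl)-3,5-bis(triisopropylsilyloxy)phenol
Product: 12 2-hydroxy-3,5-bis(3-methylbut-2-enyl)-4,6-bis(triisopropylsilyloxy)benzaldehyde
Conditions: MgCl2, Et3N, (CH2O)n, THF, reflux; cold 1 M HCl work-up
Reagents that add atoms: paraformaldehyde (as formaldehyde), C=O
Why: Casnati–Skattebøl ortho-formylation: the magnesium phenoxide delivers formaldehyde to the only unsubstituted ring carbon and a second formaldehyde oxidises the hydroxymethyl intermediate by hydride transfer, all without acid, so that the ortho-prenylphenol does not close to a chroman and the silyl ethers stay in place.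

Step 5
Reactants: 12 2-hydroxy-3,5-bis(3-methylbut-2-enyl)-4,6-bis(triisopropylsilyloxy)benzaldehyde
Product: 13 1-[2-hydroxy-3,5-bis(3-methylbut-2-enyl)-4,6-bis(triisopropylsilyloxy)phenyl]prop-2-yn-1-ol (racemic)
Conditions: HC≡CMgBr (3 equiv), THF, −20 → 0 °C; aq NH4Cl
Reagents that add atoms: ethynylmagnesium bromide, C#C[Mg]Br
Why: Grignard 1,2-addition to the salicylaldehyde after the first equivalent has deprotonated the phenol; the carbinol centre forms racemic and is erased by the oxidation in step 6, and the low temperature keeps the magnesium alkoxide from taking over the neighbouring silyl group.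

Step 6
Reactants: 13 1-[2-hydroxy-3,5-bis(3-methylbut-2-enyl)-4,6-bis(triisopropylsilyloxy)phenyl]prop-2-yn-1-ol
Product: 16 6,8-bis(3-methylbut-2-enyl)-5,7-bis(triisopropylsilyloxy)-4H-chromen-4-one, via ynone 14 (not isolated), via enaminone 15 (not isolated)
Conditions: MnO2, CH2Cl2, 25 °C; filter; Et2NH, EtOH, 25 °C; then AcOH, 50 °C
Reagents that add atoms: none
Why: MnO2 oxidises the benzylic propargylic alcohol to ynone 14, diethylamine adds in aza-Michael fashion to give enaminone 15, and acetic acid promotes addition of the phenol oxygen to C2 with loss of diethylamine (6-endo addition–elimination), which closes ring C as the chromone.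

Step 7
Reactants: 17 4-bromobenzene-1,3-diol; 18 3-methylbut-2-enal
Product: 19 6-bromo-2,2-dimethyl-2H-chromen-7-ol
Conditions: ethylenediammonium diacetate (10 mol %), toluene, reflux
Reagents that add atoms: none
Why: Amine-salt-catalysed Knoevenagel-type condensation at the unsubstituted carbon ortho to one hydroxyl and para to the other, followed by oxa-6π electrocyclisation of the ortho-quinone methide, should give the 2,2-dimethyl-2H-chromene with bromine at C6 and the free hydroxyl at C7.

Step 8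
Reactants: 19 6-bromo-2,2-dimethyl-2H-chromen-7-ol
Product: 20 6-bromo-7-(methoxymethoxy)-2,2-dimethyl-2H-chromene
Conditions: MeOCH2Cl, i-Pr2NEt, CH2Cl2, 0 → 25 °C
Reagents that add atoms: chloromethyl methyl ether, COCCl
Why: Base-mediated O-alkylation of the phenol (Williamson-type) installs a methoxymethyl ether that withstands organolithium and aqueous base and is small enough not to block the later arylation.

Step 9
Reactants: 20 6-bromo-7-(methoxymethoxy)-2,2-dimethyl-2H-chromene
Product: 22 [7-(methoxymethoxy)-2,2-dimethyl-2H-chromen-6-yl]boronic acid, via aryllithium 21 (not isolated)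
Conditions: n-BuLi, THF, −78 °C; B(Oi-Pr)3, −78 → 0 °C; aq NH4Cl
Reagents that add atoms: triisopropyl borate, CC(C)OB(OC(C)C)OC(C)C; water, O
Why: Bromine–lithium exchange at −78 °C gives aryllithium 21, which is trapped by the borate ester and hydrolysed under near-neutral conditions that leave the methoxymethyl ether and the chromene untouched.

Step 10
Reactants: 16 6,8-bis(3-methylbut-2-enyl)-5,7-bis(triisopropylsilyloxy)-4H-chromen-4-one; 22 [7-(methoxymethoxy)-2,2-dimethyl-2H-chromen-6-yl]boronic acid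
Product: 23 (2S)-2-[7-(methoxymethoxy)-2,2-dimethyl-2H-chromen-6-yl]-6,8-bis(3-methylbut-2-enyl)-5,7-bis(triisopropylsilyloxy)-2,3-dihydro-4H-chromen-4-one
Conditions: [RhCl(C2H4)2]2 (3 mol %), (S)-MeO-F12-BIPHEP (6.6 mol %), 22 (3 equiv), aq K3PO4, toluene, 40 °C
Reagents that add atoms: none
Why: Rhodium-catalysed asymmetric 1,4-addition of an arylboronic acid to an enone (Hayashi–Miyaura reaction), in which the aryl–rhodium species (monovalent rhodium) held in the chiral pocket of the electron-poor (S)-bisphosphine inserts the C2=C3 bond of the chromone from one face and water protonates the rhodium enolate; the (S)-ligand is expected to give (2S) by the quadrant model stated in the assumption.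

Step 11
Reactants: 23 (2S)-2-[7-(methoxymethoxy)-2,2-dimethyl-2H-chromen-6-yl]-6,8-bis(3-methylbut-2-enyl)-5,7-bis(triisopropylsilyloxy)-2,3-dihydro-4H-chromen-4-one
Product: 25 (2S)-2-(7-hydroxy-2,2-dimethyl-2H-chromen-6-yl)-6,8-bis(3-methylbut-2-enyl)-5,7-bis(triisopropylsilyloxy)-2,3-dihydro-4H-chromen-4-one, via aryl trimethylsilyl ether 24 (not isolated)
Conditions: Me3SiOTf, 2,2'-bipyridyl, CH2Cl2, 0 → 25 °C; then H2O
Reagents that add atoms: none
Why: Lewis-acid acetal cleavage with the Me3SiOTf–2,2'-bipyridyl pair converts the aryl methoxymethyl ether into aryl trimethylsilyl ether 24, which water hydrolyses on work-up, so that no protic acid meets the chromene double bond or the prenyl groups and C2 is untouched.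

Step 12
Reactants: 25 (2S)-2-(7-hydroxy-2,2-dimethyl-2H-chromen-6-yl)-6,8-bis(3-methylbut-2-enyl)-5,7-bis(triisopropylsilyloxy)-2,3-dihydro-4H-chromen-4-one
Product: 26 euchrenone a3
Conditions: Bu4NF, AcOH (1:1), THF, 0 °C
Reagents that add atoms: none
Why: Fluoride-mediated cleavage of the two aryl silyl ethers, buffered with acetic acid so that no phenoxide or enolate can open ring C by retro-oxa-Michael reaction and racemise C2.

**Compound list**

1 | ethyl 4-methylpent-3-enoate | CCOC(=O)CC=C(C)C | starting material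
2 | lithium 5-methylhex-4-en-1-yn-1-olate | CC(C)=CCC#C[O-].[Li+] | intermediate
3 | triisopropyl[(5-methylhex-4-en-1-yn-1-yl)oxy]silane | CC(C)=CCC#CO[Si](C(C)C)(C(C)C)C(C)C | intermediate
4 | diketene (4-methylideneoxetan-2-one) | C=C1CC(=O)O1 | starting material
5 | ketene (ethenone) | C=C=O | intermediate
6 | 2-(3-methylbut-2-enyl)-3-(triisopropylsilyloxy)cyclobut-2-en-1-one | CC(C)=CCC1=C(O[Si](C(C)C)(C(C)C)C(C)C)CC1=O | intermediate
7 | 2-(3-methylbut-2-enyl)-3-(triisopropylsilyloxy)buta-1,3-dien-1-one | CC(C)=CCC(=C=O)C(=C)O[Si](C(C)C)(C(C)C)C(C)C | intermediate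
8 | 2,4-bis(3-methylbut-2-enyl)-3-(triisopropylsilyloxy)-4-[1-(triisopropylsilyloxy)ethenyl]cyclobut-2-en-1-one (racemic) | CC(C)=CCC1=C(O[Si](C(C)C)(C(C)C)C(C)C)C(CC=C(C)C)(C(=C)O[Si](C(C)C)(C(C)C)C(C)C)C1=O | intermediate
9 | 2,4-bis(3-methylbut-2-enyl)-3,5-bis(triisopropylsilyloxy)hexa-1,3,5-trien-1-one | CC(C)=CCC(=C=O)C(O[Si](C(C)C)(C(C)C)C(C)C)=C(CC=C(C)C)C(=C)O[Si](C(C)C)(C(C)C)C(C)C | intermediate
10 | 2,4-bis(3-methylbut-2-enyl)-3,5-bis(triisopropylsilyloxy)cyclohexa-2,4-dien-1-one | CC(C)=CCC1=C(O[Si](C(C)C)(C(C)C)C(C)C)C(CC=C(C)C)=C(O[Si](C(C)C)(C(C)C)C(C)C)CC1=O | intermediate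
11 | 2,4-bis(3-methylbut-2-enyl)-3,5-bis(triisopropylsilyloxy)phenol | CC(C)=CCc1c(O)cc(O[Si](C(C)C)(C(C)C)C(C)C)c(CC=C(C)C)c1O[Si](C(C)C)(C(C)C)C(C)C | intermediate
12 | 2-hydroxy-3,5-bis(3-methylbut-2-enyl)-4,6-bis(triisopropylsilyloxy)benzaldehyde | CC(C)=CCc1c(O)c(C=O)c(O[Si](C(C)C)(C(C)C)C(C)C)c(CC=C(C)C)c1O[Si](C(C)C)(C(C)C)C(C)C | intermediate
13 | 1-[2-hydroxy-3,5-bis(3-methylbut-2-enyl)-4,6-bis(triisopropylsilyloxy)phenyl]prop-2-yn-1-ol (racemic) | CC(C)=CCc1c(O)c(C(O)C#C)c(O[Si](C(C)C)(C(C)C)C(C)C)c(CC=C(C)C)c1O[Si](C(C)C)(C(C)C)C(C)C | intermediate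
14 | 1-[2-hydroxy-3,5-bis(3-methylbut-2-enyl)-4,6-bis(triisopropylsilyloxy)phenyl]prop-2-yn-1-one | CC(C)=CCc1c(O)c(C(=O)C#C)c(O[Si](C(C)C)(C(C)C)C(C)C)c(CC=C(C)C)c1O[Si](C(C)C)(C(C)C)C(C)C | intermediate
15 | (E)-3-(diethylamino)-1-[2-hydroxy-3,5-bis(3-methylbut-2-enyl)-4,6-bis(triisopropylsilyloxy)phenyl]prop-2-en-1-one | CCN(CC)/C=C/C(=O)c1c(O)c(CC=C(C)C)c(O[Si](C(C)C)(C(C)C)C(C)C)c(CC=C(C)C)c1O[Si](C(C)C)(C(C)C)C(C)C | intermediate
16 | 6,8-bis(3-methylbut-2-enyl)-5,7-bis(triisopropylsilyloxy)-4H-chromen-4-one | CC(C)=CCc1c(O[Si](C(C)C)(C(C)C)C(C)C)c(CC=C(C)C)c2c(c1O[Si](C(C)C)(C(C)C)C(C)C)C(=O)C=CO2 | intermediate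
17 | 4-bromobenzene-1,3-diol (4-bromoresorcinol) | Oc1ccc(Br)c(O)c1 | starting material
18 | 3-methylbut-2-enal | CC(C)=CC=O | starting material
19 | 6-bromo-2,2-dimethyl-2H-chromen-7-ol | CC1(C)C=Cc2cc(Br)c(O)cc2O1 | intermediate
20 | 6-bromo-7-(methoxymethoxy)-2,2-dimethyl-2H-chromene | COCOc1cc2OC(C)(C)C=Cc2cc1Br | intermediate
21 | [7-(methoxymethoxy)-2,2-dimethyl-2H-chromen-6-yl]lithium | [Li]c1cc2C=CC(C)(C)Oc2cc1OCOC | intermediate
22 | [7-(methoxymethoxy)-2,2-dimethyl-2H-chromen-6-yl]boronic acid | COCOc1cc2OC(C)(C)C=Cc2cc1B(O)O | intermediate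
23 | (2S)-2-[7-(methoxymethoxy)-2,2-dimethyl-2H-chromen-6-yl]-6,8-bis(3-methylbut-2-enyl)-5,7-bis(triisopropylsilyloxy)-2,3-dihydro-4H-chromen-4-one | CC(C)=CCc1c(O[Si](C(C)C)(C(C)C)C(C)C)c(CC=C(C)C)c2c(c1O[Si](C(C)C)(C(C)C)C(C)C)C(=O)C[C@@H](c1cc3c(cc1OCOC)OC(C)(C)C=C3)O2 | intermediate
24 | (2S)-2-[2,2-dimethyl-7-(trimethylsilyloxy)-2H-chromen-6-yl]-6,8-bis(3-methylbut-2-enyl)-5,7-bis(triisopropylsilyloxy)-2,3-dihydro-4H-chromen-4-one | CC(C)=CCc1c(O[Si](C(C)C)(C(C)C)C(C)C)c(CC=C(C)C)c2c(c1O[Si](C(C)C)(C(C)C)C(C)C)C(=O)C[C@@H](c1cc3c(cc1O[Si](C)(C)C)OC(C)(C)C=C3)O2 | intermediate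
25 | (2S)-2-(7-hydroxy-2,2-dimethyl-2H-chromen-6-yl)-6,8-bis(3-methylbut-2-enyl)-5,7-bis(triisopropylsilyloxy)-2,3-dihydro-4H-chromen-4-one | CC(C)=CCc1c(O[Si](C(C)C)(C(C)C)C(C)C)c(CC=C(C)C)c2c(c1O[Si](C(C)C)(C(C)C)C(C)C)C(=O)C[C@@H](c1cc3c(cc1O)OC(C)(C)C=C3)O2 | intermediate
26 | euchrenone a3, (2S)-5,7-dihydroxy-2-(7-hydroxy-2,2-dimethyl-2H-chromen-6-yl)-6,8-bis(3-methylbut-2-enyl)-2,3-dihydro-4H-chromen-4-one | CC(C)=CCc1c(O)c(CC=C(C)C)c2c(c1O)C(=O)C[C@@H](c1cc3c(cc1O)OC(C)(C)C=C3)O2 | target

**Step count**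

Total: 12 steps. Longest linear sequence: 9 steps (steps 1, 2, 3, 4, 5, 6, 10, 11, 12); the ring B branch (steps 7, 8, 9) joins at step 10.

**Steps most likely to fail**

Step 3. The donor-stabilised cyclobutenone 6 may open only at temperatures at which siloxyalkyne 3 rearranges to a silylketene by 1,3-silyl shift. Alternatively, vinylketene 7 may dimerise or acylate the product phenol before the alkyne intercepts it. The fallback gives up the construction of ring A and prenylates a purchased phloroglucinol ring. No numbered compound ahead of step 3 holds ring A, so it sets out from purchased 2,4,6-trihydroxybenzaldehyde F1 in place of compounds 1 to 11 and comes back to the route at aldehyde 12, which also by-passes step 4. Twofold C-prenylation of F1 (prenyl bromide, 1,8-diazabicyclo[5.4.0]undec-7-ene, THF, 0 °C) should give 2,4,6-trihydroxy-3,5-bis(3-methylbut-2-enyl)benzaldehyde F2, with O-prenylated and geminally diprenylated material to be separated. Silylation with i-Pr3SiOTf (2.1 equiv) and 2,6-lutidine in CH2Cl2 should leave the hydroxyl that is hydrogen-bonded to the formyl group free and give 12.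

Step 10. The electron-rich, ortho-substituted boronic acid 22 may protodeboronate faster than it transmetalates and inserts into the vinylogous ester. The ortho substituent may also erode face selectivity, and base may open the product to the chalcone. The fallback forms the C2–aryl bond without stereochemistry and sets C2 by hydride delivery; it sets out from aldehyde 12 and bromide 20 and comes back at 23. Sonogashira coupling of 20 with ethynyltrimethylsilane (Pd(PPh3)2Cl2, CuI, Et3N) should give trimethyl{[7-(methoxymethoxy)-2,2-dimethyl-2H-chromen-6-yl]ethynyl}silane F3, and K2CO3 in MeOH the alkyne 6-ethynyl-7-(methoxymethoxy)-2,2-dimethyl-2H-chromene F4. The magnesium acetylide of F4 (EtMgBr, THF) would add to 12 to give 1-[2-hydroxy-3,5-bis(3-methylbut-2-enyl)-4,6-bis(triisopropylsilyloxy)phenyl]-3-[7-(methoxymethoxy)-2,2-dimethyl-2H-chromen-6-yl]prop-2-yn-1-ol F5. MnO2 would oxidise it to 1-[2-hydroxy-3,5-bis(3-methylbut-2-enyl)-4,6-bis(triisopropylsilyloxy)phenyl]-3-[7-(methoxymethoxy)-2,2-dimethyl-2H-chromen-6-yl]prop-2-yn-1-one F6. Diethylamine would add to the ynone to give 3-(diethylamino)-1-[2-hydroxy-3,5-bis(3-methylbut-2-enyl)-4,6-bis(triisopropylsilyloxy)phenyl]-3-[7-(methoxymethoxy)-2,2-dimethyl-2H-chromen-6-yl]prop-2-en-1-one F7, and acetic acid would close it to the flavone 2-[7-(methoxymethoxy)-2,2-dimethyl-2H-chromen-6-yl]-6,8-bis(3-methylbut-2-enyl)-5,7-bis(triisopropylsilyloxy)-4H-chromen-4-one F8. Copper hydride asymmetric conjugate reduction of the flavone (Cu(OAc)2, DTBM-SEGPHOS, (EtO)2MeSiH in slight excess only, t-BuOH, toluene, 0 °C) should give 23, the limited silane and low temperature sparing the chromene double bond. The ligand enantiomer that delivers hydride to the face giving (2S) would be fixed on a model flavone.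

Step 4. The C–C bond formation between the magnesium phenoxide and formaldehyde may stall at a carbon flanked by a triisopropylsilyloxy group, or the hydroxymethyl intermediate may condense with a second phenol instead of being oxidised. The fallback brings in the carbonyl carbon by acyl transfer from oxygen; it sets out from phenol 11 and comes back at chromone 16, by-passing steps 5 and 6. Acetylation (Ac2O, Et3N, 4-dimethylaminopyridine) should give 2,4-bis(3-methylbut-2-enyl)-3,5-bis(triisopropylsilyloxy)phenyl acetate F9. Photo-Fries rearrangement (254 nm, cyclohexane) should move the acetyl group to the only free ortho carbon and give 1-[2-hydroxy-3,5-bis(3-methylbut-2-enyl)-4,6-bis(triisopropylsilyloxy)phenyl]ethan-1-one F10. Condensation with N,N-dimethylformamide dimethyl acetal (toluene, 90 °C) should give (E)-3-(dimethylamino)-1-[2-hydroxy-3,5-bis(3-methylbut-2-enyl)-4,6-bis(triisopropylsilyloxy)phenyl]prop-2-en-1-one F11, which acetic acid at 50 °C would close to 16.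

**Further compounds**

F1 | step 3 | 2,4,6-trihydroxybenzaldehyde | O=Cc1c(O)cc(O)cc1O
F2 | step 3 | 2,4,6-trihydroxy-3,5-bis(3-methylbut-2-enyl)benzaldehyde | CC(C)=CCc1c(O)c(CC=C(C)C)c(O)c(C=O)c1O
F3 | step 10 | trimethyl{[7-(methoxymethoxy)-2,2-dimethyl-2H-chromen-6-yl]ethynyl}silane | COCOc1cc2OC(C)(C)C=Cc2cc1C#C[Si](C)(C)C
F4 | step 10 | 6-ethynyl-7-(methoxymethoxy)-2,2-dimethyl-2H-chromene | COCOc1cc2OC(C)(C)C=Cc2cc1C#C
F5 | step 10 | 1-[2-hydroxy-3,5-bis(3-methylbut-2-enyl)-4,6-bis(triisopropylsilyloxy)phenyl]-3-[7-(methoxymethoxy)-2,2-dimethyl-2H-chromen-6-yl]prop-2-yn-1-ol (racemic) | CC(C)=CCc1c(O)c(C(O)C#Cc2cc3C=CC(C)(C)Oc3cc2OCOC)c(O[Si](C(C)C)(C(C)C)C(C)C)c(CC=C(C)C)c1O[Si](C(C)C)(C(C)C)C(C)C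
F6 | step 10 | 1-[2-hydroxy-3,5-bis(3-methylbut-2-enyl)-4,6-bis(triisopropylsilyloxy)phenyl]-3-[7-(methoxymethoxy)-2,2-dimethyl-2H-chromen-6-yl]prop-2-yn-1-one | CC(C)=CCc1c(O)c(C(=O)C#Cc2cc3C=CC(C)(C)Oc3cc2OCOC)c(O[Si](C(C)C)(C(C)C)C(C)C)c(CC=C(C)C)c1O[Si](C(C)C)(C(C)C)C(C)C
F7 | step 10 | 3-(diethylamino)-1-[2-hydroxy-3,5-bis(3-methylbut-2-enyl)-4,6-bis(triisopropylsilyloxy)phenyl]-3-[7-(methoxymethoxy)-2,2-dimethyl-2H-chromen-6-yl]prop-2-en-1-one | CCN(CC)C(=CC(=O)c1c(O)c(CC=C(C)C)c(O[Si](C(C)C)(C(C)C)C(C)C)c(CC=C(C)C)c1O[Si](C(C)C)(C(C)C)C(C)C)c1cc2C=CC(C)(C)Oc2cc1OCOC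
F8 | step 10 | 2-[7-(methoxymethoxy)-2,2-dimethyl-2H-chromen-6-yl]-6,8-bis(3-methylbut-2-enyl)-5,7-bis(triisopropylsilyloxy)-4H-chromen-4-one | CC(C)=CCc1c(O[Si](C(C)C)(C(C)C)C(C)C)c(CC=C(C)C)c2c(c1O[Si](C(C)C)(C(C)C)C(C)C)C(=O)C=C(c1cc3c(cc1OCOC)OC(C)(C)C=C3)O2
F9 | step 4 | 2,4-bis(3-methylbut-2-enyl)-3,5-bis(triisopropylsilyloxy)phenyl acetate | CC(C)=CCc1c(OC(C)=O)cc(O[Si](C(C)C)(C(C)C)C(C)C)c(CC=C(C)C)c1O[Si](C(C)C)(C(C)C)C(C)C
F10 | step 4 | 1-[2-hydroxy-3,5-bis(3-methylbut-2-enyl)-4,6-bis(triisopropylsilyloxy)phenyl]ethan-1-one | CC(C)=CCc1c(O)c(C(C)=O)c(O[Si](C(C)C)(C(C)C)C(C)C)c(CC=C(C)C)c1O[Si](C(C)C)(C(C)C)C(C)C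
F11 | step 4 | (E)-3-(dimethylamino)-1-[2-hydroxy-3,5-bis(3-methylbut-2-enyl)-4,6-bis(triisopropylsilyloxy)phenyl]prop-2-en-1-one | CN(C)/C=C/C(=O)c1c(O)c(CC=C(C)C)c(O[Si](C(C)C)(C(C)C)C(C)C)c(CC=C(C)C)c1O[Si](C(C)C)(C(C)C)C(C)C
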